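## The problem

Compound 18 is a flavonol: a benzene ring A fused to a 4-pyranone ring C, with a 3,4,5-trimethoxyphenyl ring B on C2, free hydroxyl groups on C3 and C5, and methoxy groups on C7 and C8. The molecule is flat and has no stereocentre, so the work lies in regiochemistry and in telling seven oxygen atoms apart. Ring A is the awkward part: C4a sits between two oxygen-bearing carbons (C5 and C8a), and only closure through the oxygen next to the C8 methoxy group gives the 5,7,8 pattern, while closure through the other gives the 5,6,7 isomer. These two oxygens must therefore be distinguished before ring C closes, and hot protic acid must be avoided once the 5-hydroxyl is free, because ring opening and reclosure (Wessely–Moser) could exchange them. Both hydroxyl groups of 18 flank the C4 carbonyl, so a chelating Lewis acid can unmask them late, but five aryl methyl ethers must survive that. The electron-rich rings are open to oxidants and to stray electrophiles such as benzyl cations, an acetal protecting group does not tolerate acid, and an open-chain 2-alkoxy-1,3-diketone is cleaved by hydroxide or alkoxide (retro-Claisen). The feature exploited is C4: a carbonyl carbon with only two neighbours, the aryl carbon C4a and the oxygen-bearing C3. In the ring-opened form C3 is the alpha carbon of an aryl ketone, so C4 can enter as carbon monoxide between an aryl–palladium bond at C4a and an enolate carbon at C3.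

## Retrosynthesis

**18 to 17.** No skeletal bond is cut; the O–methyl bond at C5 and the O–benzyl bond at C3 are added back, giving 3-benzyloxy-5-methoxyflavone 17. Both oxygens lie beside the C4 carbonyl, so one chelating Lewis acid can free them together at the end. Carrying them free would instead put two acidic, chelating hydroxyls into the palladium step and a second phenol into the ring closure. In 17 all seven oxygens are masked, five of them as in the target. The forward step must cleave one methyl ether out of six and must not open the pyranone.

**17 to 15.** The O1–C2 bond of ring C is cut, which opens the pyranone to the 2-benzyloxy-1,3-diketone 15; the free phenol 16 lies between them. The neighbouring cut at O1–C8a would need a leaving group on ring A and would not settle which ortho oxygen ends up in the ring. In 15 the C8a oxygen is a methoxymethyl acetal and the C5 oxygen a methyl ether, so acid liberates one phenol only and the ring A pattern cannot be scrambled. The forward reaction is a cyclodehydration driven by formation of the aromatic pyranone, and it must leave benzyl and methyl ethers alone.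

**15 to 7, 12 and 13.** The C4a–C4 and C4–C3 bonds are cut together, so C4 becomes carbon monoxide 13, ring A becomes aryl iodide 7 and the rest becomes the alpha-benzyloxy ketone 12.
- A Claisen-type cut of C4–C3 alone would need a ring A acyl compound. Making that by acylation of a tetraoxygenated benzene raises the same positional question once more.
- Here the iodine marks C4a, and 12 brings C2, C3, ring B and the protected 3-oxygen.
- The precursors are two arenes of similar size and a gas, which makes the route convergent.
- The forward reaction must insert carbon monoxide faster than it arylates the enolate directly, and must acylate the enolate at carbon.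

**7 to 1.** The C–I bond is cut to arene 5 through aryllithium 6. Electrophilic iodination of 5 would not distinguish its two free positions, whereas deprotonation is steered by the acetal. The methyl ether of 5 goes back to phenol 4, whose hydroxyl comes from the formyl group of aldehyde 2 by aryl migration (formate 3). Aldehyde 2 is the acetal of commercial 1, in which the future C8a oxygen is already the only free hydroxyl. Each forward step is a standard operation; only the site of lithiation needs attention.

**12 to 8 and 10.** The aryl–carbonyl bond is cut to Grignard reagent 11, from bromide 10, and Weinreb amide 9, from acid chloride 8. Friedel–Crafts acylation of a vicinal trimethoxybenzene would enter next to a methoxy group and give the wrong pattern, so the bromide fixes the position. The forward addition must stop at the ketone, which the Weinreb amide ensures.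

## Roads not taken

**Alternative 1: aryne insertion into an acrylic acid.**
- Cut: O1–C8a, C4a–C4 and O1–C2 in one step. Ring A would come from aryne A3, generated with CsF from silyl bis-triflate A1; O1, C2, C3 and C4 would come from the beta-methoxyacrylic acid A2.
- Forward step: the carboxylate adds to A3, the aryl anion takes over the acyl group (net insertion into the C–O bond of the acid), and the phenoxide closes ring C by addition–elimination, giving chromone triflate A4.
- Merits: ring C is closed in the coupling step itself, and the C5 oxygen arrives as a triflate, already distinct from the methyl ethers. In these two respects it is better than the chosen plan, which needs a separate cyclodehydration and a late demethylation.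
- Weak points: the carbanion formed from A1 at C4a has a triflate on either side and can expel either one, so two arynes are possible. Even with A3, the carboxylate must add at the carbon next to the methoxy group; triflate and methoxy both direct, and the outcome rests on the triflate being the stronger. A1 is a pentasubstituted benzene that would take more steps than 7, and A2 must also be made. Two further steps (triflate hydrolysis, debenzylation) would still be needed.
- Comparison: the chosen plan fixes C4a by a C–I bond and C8a by an acetal, uses a separately precedented cyclodehydration, and relies on chelation-controlled demethylation, a well-established operation on 5-methoxyflavones.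

**Alternative 2: umpolung closure at C3–C4.**
- Cut: C3–C4 of a 3-hydroxychroman-4-one, leading to dialdehyde A5, in which a ring A aldehyde carbon is C4 and an aryloxy-acetaldehyde carbon is C3.
- Forward step: an N-heterocyclic carbene would convert A5 into the cyclic acyloin A6 (trans, racemic). Dehydrogenation and debenzylation would then give 18.
- Merits: no metal and no carbon monoxide, and the 3-hydroxyl is formed free, with no protecting group at C3. The chosen plan answers this only with a benzyl ether that leaves in the same final operation as the 5-methyl group.
- Weak points: the carbene must form its acyl anion equivalent at the hindered aromatic aldehyde flanked by two oxygens and not at the unhindered aliphatic one; the reverse gives the 4-hydroxychroman-3-one. The aliphatic aldehyde carries an aryloxy leaving group on its alpha carbon, so its carbene adduct can expel the ring A phenoxide and break the substrate apart. A5 is an enolisable alpha-aryl-alpha-aryloxy aldehyde that would be hard to make and keep, and building it still requires the C5/C8a distinction on ring A. The two stereocentres of A6 are made only to be destroyed by an extra oxidation.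
- Comparison: the chosen plan has no step whose chemoselectivity runs against the inherent reactivity of the substrate, and no oxidation-state adjustment after the key step.

**Alternative 3: ring A built on a kojic acid pyranone.**
- Cut: C4a–C5, so ring C comes first, from kojic acid A7, and ring A is closed last from ketoester A8.
- Forward step: base would turn A8 into an extended enolate that attacks the ester carbon through C4a (Claisen); enolisation then gives 5,7-dihydroxyflavone A9. Selective 7-O-methylation and debenzylation would follow.
- Merits: A7 is very cheap, ring A cannot be formed with the wrong pattern, and the 5-hydroxyl appears free and hydrogen-bonded, so no demethylation is needed. On this last point it is better than the chosen plan. The 7-hydroxyl, being the more acidic, should be methylated selectively.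
- Weak points: A8 needs arylation of the pyranone and a multistep build-up of the methoxy-oxobutanoate chain. The ring closure asks a pyranone ring carbon to act as the nucleophile of a dianion, which has little support on such substrates. 4-Pyranones are also opened by the basic conditions required.
- Comparison: the chosen plan is shorter and every step belongs to a known reaction type; it pays with one late demethylation and with reliance on the site of a lithiation.

Key step: step 7

Remark on the chemistry: diketone 15 and phenol 16 are expected to exist largely as enol tautomers; they are drawn and counted in the diketo form.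

## Route

Step 1
Reactants: 1 3-hydroxy-4,5-dimethoxybenzaldehyde
Product: 2 3,4-dimethoxy-5-(methoxymethoxy)benzaldehyde
Conditions: MOMCl, K2CO3, acetone, 0 °C → rt
Reagents that add atoms: chloromethyl methyl ether (MOMCl), COCCl
Why: Williamson-type O-alkylation of the phenoxide by the reactive alpha-chloro ether; the aldehyde is untouched and the future C8a oxygen is now marked as an acetal.

Step 2
Reactants: 2 3,4-dimethoxy-5-(methoxymethoxy)benzaldehyde
Product: 4 3,4-dimethoxy-5-(methoxymethoxy)phenol, via aryl formate 3 (not isolated)
Conditions: mCPBA, CH2Cl2, 0 °C → rt; then K2CO3, MeOH, rt; aq. NH4Cl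
Reagents that add atoms: 3-chloroperoxybenzoic acid (mCPBA), O=C(OO)c1cccc(Cl)c1
Why: Baeyer–Villiger oxidation; the electron-rich aryl group migrates in preference to hydride to give formate 3, which methanol transesterifies under mild base, and the acetal should survive the weakly acidic peracid medium.

Step 3
Reactants: 4 3,4-dimethoxy-5-(methoxymethoxy)phenol
Product: 5 1,2,5-trimethoxy-3-(methoxymethoxy)benzene
Conditions: MeI, K2CO3, acetone, reflux
Reagents that add atoms: iodomethane, CI
Why: Williamson ether synthesis on the phenoxide of 4; it fixes the future 5-oxygen as a methyl ether.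

Step 4
Reactants: 5 1,2,5-trimethoxy-3-(methoxymethoxy)benzene
Product: 7 2-iodo-1,4,5-trimethoxy-3-(methoxymethoxy)benzene, via aryllithium 6 (not isolated)
Conditions: n-BuLi, Et2O, 0 °C → rt; then I2, THF, −78 °C → rt
Reagents that add atoms: iodine, II
Why: Directed ortho-metalation; n-BuLi is held by the bidentate methoxymethoxy group, a stronger director than methoxy, and removes the proton between it and the lone methoxy group, whereas the other ring proton lies between two methoxy groups only; iodinolysis of 6 gives 7.

Step 5
Reactants: 8 benzyloxyacetyl chloride
Product: 9 2-(benzyloxy)-N-methoxy-N-methylacetamide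
Conditions: MeNHOMe·HCl, K2CO3, EtOAc/H2O, 0 °C → rt
Reagents that add atoms: N,O-dimethylhydroxylamine hydrochloride, CNOC.Cl
Why: Schotten–Baumann N-acylation gives the Weinreb amide; aqueous carbonate takes up the hydrogen chloride.

Step 6
Reactants: 10 5-bromo-1,2,3-trimethoxybenzene; 9 2-(benzyloxy)-N-methoxy-N-methylacetamide
Product: 12 2-(benzyloxy)-1-(3,4,5-trimethoxyphenyl)ethan-1-one, via Grignard reagent 11 (not isolated)
Conditions: Mg, I2 (cat.), THF, reflux; then 9, THF, 0 °C → rt; aq. NH4Cl
Reagents that add atoms: none
Why: Magnesium insertion gives 11, and its addition to 9 stops at the chelated tetrahedral adduct, which collapses to the ketone only on work-up (Weinreb ketone synthesis), so no tertiary alcohol should form.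

Step 7
Reactants: 7 2-iodo-1,4,5-trimethoxy-3-(methoxymethoxy)benzene; 12 2-(benzyloxy)-1-(3,4,5-trimethoxyphenyl)ethan-1-one; 13 carbon monoxide
Product: 15 rac-2-(benzyloxy)-1-[3,4,6-trimethoxy-2-(methoxymethoxy)phenyl]-3-(3,4,5-trimethoxyphenyl)propane-1,3-dione, via sodium enolate 14 (not isolated)
Conditions: 12 (2 equiv), NaN(SiMe3)2 (2 equiv), THF, 0 °C; then 7, Pd(dba)2 (5 mol %), Xantphos (5 mol %), CO 13 (1 atm), dioxane, 80 °C; aq. NH4Cl
Reagents that add atoms: none
Why: This is a palladium-catalysed carbonylative alpha-arylation of a ketone, a known three-component coupling of aryl iodides, carbon monoxide and ketone enolates: zerovalent palladium formed from Pd(dba)2 and Xantphos inserts into the C–I bond of 7, and 13 then inserts into the aryl–palladium bond of the divalent palladium intermediate, a step that relieves the crowding by the two ortho oxygens. Enolate 14 replaces iodide on the aroylpalladium centre through carbon and reductive elimination forms the C4–C3 bond, so the C4a–C4 and C4–C3 bonds are made and C4 is the carbon of 13. No ring closes. The new stereocentre at the central carbon lies between two carbonyl groups, forms racemic and needs no control, because it is enolised in the flask and becomes the sp2 carbon C3 in step 8. Carbonylative against direct coupling should be secured by the CO atmosphere, the chelating wide-bite-angle bisphosphine and the doubly ortho-substituted iodide, for which direct arylation is slow. C- against O-acylation should be secured by the soft acylpalladium electrophile and by the diketonate being the thermodynamic sink, to which excess enolate would transacylate any enol ester. The second equivalent of 14 deprotonates 15 as it forms, which guards against a second acylation and retro-Claisen cleavage, and the buffered quench returns the neutral diketone with the acetal intact.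

Step 8
Reactants: 15 rac-2-(benzyloxy)-1-[3,4,6-trimethoxy-2-(methoxymethoxy)phenyl]-3-(3,4,5-trimethoxyphenyl)propane-1,3-dione
Product: 17 3-(benzyloxy)-5,7,8-trimethoxy-2-(3,4,5-trimethoxyphenyl)-4H-chromen-4-one, via free phenol 16 (not isolated)
Conditions: conc. HCl (cat.), MeOH, 60 °C
Reagents that add atoms: none
Why: Acid-catalysed acetal methanolysis frees the C8a hydroxyl, the only phenol in the molecule; it adds to the ring B carbonyl (6-exo-trig hemiketalisation) and loss of water gives the aromatic 4-pyranone, the cyclodehydration of ortho-hydroxyaryl 1,3-diketones used in Baker–Venkataraman flavone syntheses; benzyl and methyl ethers are inert.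

Step 9
Reactants: 17 3-(benzyloxy)-5,7,8-trimethoxy-2-(3,4,5-trimethoxyphenyl)-4H-chromen-4-one
Product: 18 3,5-dihydroxy-7,8-dimethoxy-2-(3,4,5-trimethoxyphenyl)-4H-chromen-4-one
Conditions: BCl3, C6HMe5, CH2Cl2, −78 → 0 °C; then MeOH/H2O
Reagents that add atoms: none
Why: Lewis-acid ether cleavage; BCl3 bound at the C4 carbonyl reaches only the peri 5-methoxy group (six-membered chelate), whose methyl is removed by chloride, and it cleaves the 3-benzyl ether at low temperature while pentamethylbenzene traps the benzyl cation (Friedel–Crafts) before it can attack the electron-rich rings; the five unchelated methyl ethers should remain at or below 0 °C.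

## Compound list

1 | 3-hydroxy-4,5-dimethoxybenzaldehyde | COc1cc(C=O)cc(O)c1OC | starting material
2 | 3,4-dimethoxy-5-(methoxymethoxy)benzaldehyde | COCOc1cc(C=O)cc(OC)c1OC | intermediate
3 | 3,4-dimethoxy-5-(methoxymethoxy)phenyl formate | COCOc1cc(OC=O)cc(OC)c1OC | intermediate
4 | 3,4-dimethoxy-5-(methoxymethoxy)phenol | COCOc1cc(O)cc(OC)c1OC | intermediate
5 | 1,2,5-trimethoxy-3-(methoxymethoxy)benzene | COCOc1cc(OC)cc(OC)c1OC | intermediate
6 | [3,4,6-trimethoxy-2-(methoxymethoxy)phenyl]lithium | COCOc1c([Li])c(OC)cc(OC)c1OC | intermediate
7 | 2-iodo-1,4,5-trimethoxy-3-(methoxymethoxy)benzene | COCOc1c(I)c(OC)cc(OC)c1OC | intermediate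
8 | benzyloxyacetyl chloride | O=C(Cl)COCc1ccccc1 | starting material
9 | 2-(benzyloxy)-N-methoxy-N-methylacetamide | CON(C)C(=O)COCc1ccccc1 | intermediate
10 | 5-bromo-1,2,3-trimethoxybenzene | COc1cc(Br)cc(OC)c1OC | starting material
11 | (3,4,5-trimethoxyphenyl)magnesium bromide | COc1cc([Mg]Br)cc(OC)c1OC | intermediate
12 | 2-(benzyloxy)-1-(3,4,5-trimethoxyphenyl)ethan-1-one | COc1cc(C(=O)COCc2ccccc2)cc(OC)c1OC | intermediate
13 | carbon monoxide | [C-]#[O+] | starting material
14 | sodium (Z)-2-(benzyloxy)-1-(3,4,5-trimethoxyphenyl)ethen-1-olate (chelated Z geometry assumed; without consequence) | COc1cc(/C([O-])=C/OCc2ccccc2)cc(OC)c1OC.[Na+] | intermediate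
15 | rac-2-(benzyloxy)-1-[3,4,6-trimethoxy-2-(methoxymethoxy)phenyl]-3-(3,4,5-trimethoxyphenyl)propane-1,3-dione (racemic at the enolisable central carbon; one enantiomer drawn) | COCOc1c(C(=O)[C@H](OCc2ccccc2)C(=O)c2cc(OC)c(OC)c(OC)c2)c(OC)cc(OC)c1OC | intermediate
16 | rac-2-(benzyloxy)-1-(2-hydroxy-3,4,6-trimethoxyphenyl)-3-(3,4,5-trimethoxyphenyl)propane-1,3-dione (racemic; one enantiomer drawn) | Oc1c(C(=O)[C@H](OCc2ccccc2)C(=O)c2cc(OC)c(OC)c(OC)c2)c(OC)cc(OC)c1OC | intermediate
17 | 3-(benzyloxy)-5,7,8-trimethoxy-2-(3,4,5-trimethoxyphenyl)-4H-chromen-4-one | COc1cc(-c2oc3c(OC)c(OC)cc(OC)c3c(=O)c2OCc2ccccc2)cc(OC)c1OC | intermediate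
18 | 3,5-dihydroxy-7,8-dimethoxy-2-(3,4,5-trimethoxyphenyl)-4H-chromen-4-one (3,5-dihydroxy-7,8,3',4',5'-pentamethoxyflavone) | COc1cc(-c2oc3c(OC)c(OC)cc(O)c3c(=O)c2O)cc(OC)c1OC | target

## Step count and risks

Total steps: 9. Longest linear sequence: 7 (steps 1, 2, 3, 4, 7, 8, 9); steps 5 and 6 form the second branch.

**Step 7 (key step).**
- Most likely failure: the catalytic cycle stalls. Oxidative addition to the very electron-rich, doubly ortho-substituted iodide is slow, and the attack of a secondary alpha-alkoxy enolate on an equally crowded aroylpalladium centre is slow. Hydrodeiodination, acylation of the enolate at oxygen, or capture of the acyl group by other nucleophiles could then take over.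
- Fallback: it sets out from 7 and returns at 15 without palladium. Iodine–lithium exchange on 7 (n-BuLi, THF, −78 °C) regenerates aryllithium 6, which is formylated with DMF to 3,4,6-trimethoxy-2-(methoxymethoxy)benzaldehyde F1. Aldol addition of enolate 14 (from 12 and NaN(SiMe3)2, THF, −78 °C) to F1 gives 2-(benzyloxy)-3-hydroxy-3-[3,4,6-trimethoxy-2-(methoxymethoxy)phenyl]-1-(3,4,5-trimethoxyphenyl)propan-1-one F2 as a mixture of racemic diastereomers. Oxidation of the carbinol with Dess–Martin periodinane (CH2Cl2, rt) gives 15. C4 then comes from DMF instead of carbon monoxide.

**Step 4.**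
- Most likely failure: loss of regiocontrol in the deprotonation. The second free ring position lies between two methoxy groups and is also activated, so metalation there would lead to the isomeric iodide and eventually the 5,6,7 pattern.
- Fallback: it sets out from 5 and returns at 7, replacing the acetal by the strongest oxygen-based director for the metalation only. Acid methanolysis of 5 (HCl, MeOH) gives 2,3,5-trimethoxyphenol F3. Carbamoylation (ClCONEt2, NaH, THF) gives 2,3,5-trimethoxyphenyl N,N-diethylcarbamate F4. Metalation with s-BuLi/TMEDA (THF, −78 °C) ortho to the carbamate gives {2-[(diethylcarbamoyl)oxy]-3,4,6-trimethoxyphenyl}lithium F5, quenched cold with I2 to 2-iodo-3,5,6-trimethoxyphenyl N,N-diethylcarbamate F6. Hydrolysis (NaOH, EtOH, reflux) gives 2-iodo-3,5,6-trimethoxyphenol F7, and MOMCl/K2CO3 as in step 1 gives 7.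

**Step 9.**
- Most likely failure: over-reaction or side reaction under the Lewis acid. This could be demethylation of a further methyl ether (the central ones of the vicinal arrays are the most exposed), benzylation of ring A by the liberated benzyl cation, or incomplete 5-demethylation once the 3-oxygen has formed its own boron chelate with the carbonyl.
- Fallback: it sets out from 17 and returns at 18, separating the two deprotections. Hydrogenolysis (H2, palladium on carbon (Pd/C), EtOAc/MeOH, rt) removes the benzyl group without any cationic intermediate and gives 3-hydroxy-5,7,8-trimethoxy-2-(3,4,5-trimethoxyphenyl)-4H-chromen-4-one F8. A single chelation-controlled demethylation of the peri methoxy group with AlCl3 in MeCN then gives 18.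

## Further compounds

F1 | step 7 | 3,4,6-trimethoxy-2-(methoxymethoxy)benzaldehyde | COCOc1c(C=O)c(OC)cc(OC)c1OC
F2 | step 7 | 2-(benzyloxy)-3-hydroxy-3-[3,4,6-trimethoxy-2-(methoxymethoxy)phenyl]-1-(3,4,5-trimethoxyphenyl)propan-1-one (mixture of racemic diastereomers) | COCOc1c(C(O)C(OCc2ccccc2)C(=O)c2cc(OC)c(OC)c(OC)c2)c(OC)cc(OC)c1OC
F3 | step 4 | 2,3,5-trimethoxyphenol | COc1cc(O)c(OC)c(OC)c1
F4 | step 4 | 2,3,5-trimethoxyphenyl N,N-diethylcarbamate | CCN(CC)C(=O)Oc1cc(OC)cc(OC)c1OC
F5 | step 4 | {2-[(diethylcarbamoyl)oxy]-3,4,6-trimethoxyphenyl}lithium | CCN(CC)C(=O)Oc1c([Li])c(OC)cc(OC)c1OC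
F6 | step 4 | 2-iodo-3,5,6-trimethoxyphenyl N,N-diethylcarbamate | CCN(CC)C(=O)Oc1c(I)c(OC)cc(OC)c1OC
F7 | step 4 | 2-iodo-3,5,6-trimethoxyphenol | Oc1c(I)c(OC)cc(OC)c1OC
F8 | step 9 | 3-hydroxy-5,7,8-trimethoxy-2-(3,4,5-trimethoxyphenyl)-4H-chromen-4-one | COc1cc(-c2oc3c(OC)c(OC)cc(OC)c3c(=O)c2O)cc(OC)c1OC
A1 | alternative 1 | 4,5-dimethoxy-2-(trimethylsilyl)-1,3-phenylene bis(trifluoromethanesulfonate) | COc1cc(OS(=O)(=O)C(F)(F)F)c([Si](C)(C)C)c(OS(=O)(=O)C(F)(F)F)c1OC
A2 | alternative 1 | 2-(benzyloxy)-3-methoxy-3-(3,4,5-trimethoxyphenyl)prop-2-enoic acid (either alkene isomer) | COC(=C(OCc1ccccc1)C(=O)O)c1cc(OC)c(OC)c(OC)c1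
A3 | alternative 1 | 5,6-dimethoxy-3-[(trifluoromethanesulfonyl)oxy]benzyne (1,2-didehydrobenzene numbering) | COC1=C(OC)C#CC(OS(=O)(=O)C(F)(F)F)=C1
A4 | alternative 1 | 3-(benzyloxy)-7,8-dimethoxy-4-oxo-2-(3,4,5-trimethoxyphenyl)-4H-chromen-5-yl trifluoromethanesulfonate | COc1cc(-c2oc3c(OC)c(OC)cc(OS(=O)(=O)C(F)(F)F)c3c(=O)c2OCc2ccccc2)cc(OC)c1OC
A5 | alternative 2 | rac-6-(benzyloxy)-3,4-dimethoxy-2-[2-oxo-1-(3,4,5-trimethoxyphenyl)ethoxy]benzaldehyde | COc1cc(OCc2ccccc2)c(C=O)c(OC(C=O)c2cc(OC)c(OC)c(OC)c2)c1OC
A6 | alternative 2 | rac-(2R,3R)-5-(benzyloxy)-3-hydroxy-7,8-dimethoxy-2-(3,4,5-trimethoxyphenyl)chroman-4-one (trans; racemic, one enantiomer drawn) | COc1cc(OCc2ccccc2)c2c(c1OC)O[C@H](c1cc(OC)c(OC)c(OC)c1)[C@@H](O)C2=O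
A7 | alternative 3 | kojic acid, 5-hydroxy-2-(hydroxymethyl)-4H-pyran-4-one | O=c1cc(CO)occ1O
A8 | alternative 3 | rac-methyl 4-[5-(benzyloxy)-4-oxo-6-(3,4,5-trimethoxyphenyl)-4H-pyran-2-yl]-4-methoxy-3-oxobutanoate | COC(=O)CC(=O)C(OC)c1cc(=O)c(OCc2ccccc2)c(-c2cc(OC)c(OC)c(OC)c2)o1
A9 | alternative 3 | 3-(benzyloxy)-5,7-dihydroxy-8-methoxy-2-(3,4,5-trimethoxyphenyl)-4H-chromen-4-one | COc1cc(-c2oc3c(OC)c(O)cc(O)c3c(=O)c2OCc2ccccc2)cc(OC)c1OC
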